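Readings and results are simulated for an exercise, and the scatter is random.

Time tells me little here: over 50.0 min the north run makes target at a nearly steady pace, 8 % after 20.0 min and 19 % after 50.0 min, and within the scatter of 1.5 percentage points I can name no loss of catalyst going on during those readings.

common to all: free catalyst 80 µM; impurity 25 µM

| run | substrate | partner | remark |
|---|---|---|---|
| north | 0.050 M | 0.18 M | run made earlier |
| flask | 0.10 M | 0.180 M |  |

north run (percent of the substrate charged)

| time / min | target / % | substrate / % |
|---|---|---|
| 6.00 | 3 | 98 |
| 15.0 | 6 | 93 |
| 20.0 | 8 | 93 |
| 30.0 | 13 | 87 |
| 40.0 | 16 | 85 |
| 50.0 | 19 | 82 |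

(scatter of a reading: 1.5 percentage points)

- steps under discussion: catalyst intermediate A <-> by-product + catalyst intermediate B; partner + free catalyst <-> catalyst intermediate A; substrate + catalyst intermediate C -> catalyst intermediate D; catalyst intermediate B -> catalyst intermediate C; catalyst intermediate D <-> free catalyst + target; free catalyst + impurity -> spent catalyst
- no earlier run changes the charge of free catalyst; that part of a forecast is a guess

* factor on the rate of making target when 20 % of the substrate are converted if free catalyst is charged twice over
* factor on the rate when 20 % of the substrate are converted if free catalyst is charged at 800 µM instead

Next I turn the substrate and the partner by hand. Each factor compares two charges of catalyst at the same 20 % conversion, with [substrate] and [partner] alike on both sides, so I expect them to cancel, and even 800 µM of catalyst is 0.800 % of the substrate charged in this flask.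

That leaves the catalyst charge, and here the impurity matters. I take each impurity to remove one free catalyst for good, with the impurity as the limiting reagent of that poisoning, and from the north run I place this loss early. The crossing in my reckoning therefore lies at a catalyst charge equal to [impurity], 25 µM, and I count each catalyst unit charged above it as working. So I carry the live catalyst, the charge less the impurity, which is 55.0 µM here. Charging twice over gives 135 µM live, a factor of 2.45, and 800 µM gives 775 µM live, a factor of 14.1.

The forecast counts the same way and then says “I shade slightly downward”, giving 2.4 and 13.5, a little under my figures. The flask gives 2.45 and 14.0.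

    catalyst intermediate A ⇌ by-product + catalyst intermediate B (K = 0.0180 M, k = 55000 h⁻¹)
    partner + free catalyst ⇌ catalyst intermediate A (K = 6.80 M⁻¹, k = 6300 M⁻¹ h⁻¹)
    substrate + catalyst intermediate C → catalyst intermediate D (k = 6700 M⁻¹ h⁻¹)
    catalyst intermediate B → catalyst intermediate C (k = 2200 h⁻¹)
    catalyst intermediate D ⇌ free catalyst + target (K = 0.0240 M, k = 62000 h⁻¹)
    free catalyst + impurity → spent catalyst (k = 8.70 × 10⁶ M⁻¹ h⁻¹)

In this flask the impurity stands at 0 % of its own charge and spent catalyst at 31.2 % of the catalyst charged after 0.800 h, ahead of the moment 1.49 h at which 20 % of the substrate are converted, so the live catalyst is in place when the rate is taken. The charge over the live catalyst is 1.45, and taking the poisoning path away from this flask raises the rate at that conversion by a factor of 1.45, one part of what holds that rate down, and lowers the apparent order in free catalyst there from 1.5 to 1.0.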